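Retrosynthesis: the four O–Si bonds and the two aryl–prenyl bonds (at C2' and C3' of ring B) are cut first, then ring C is cut at C2–C3 and C4–C4a in one stroke, then the two acetal C–O bonds that lead back to an aldehyde and a phenol.
Enabling feature: C2 carries O1 and the ring B aryl group, so without C3 it is the carbon of an O-aryl oxocarbenium ion (C2=O1(+)–C8a=C4a, a cationic 2-oxadiene); C4a of ring A lies ortho to O1 and O5 and para to O7 and is the most nucleophilic arene carbon; C3–C4 is then a two-carbon ketene-type unit.
Forward: ring B (5-bromovanillin to a bis-silylated dibromocatechol aldehyde) and ring A (phloroglucinol to a 3,5-bis-silyloxyphenol) are joined as a symmetric diaryl acetal at the future C2; ring C then arises by a catalytic asymmetric formal [4+2] annulation (oxa-Povarov type) with ethoxyacetylene, whose ethoxy group carries the C4 ketone level.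
Helpers: the second aryloxy group of the acetal is the leaving group, and the two bromines hold the places of the prenyl groups so that no nucleophilic alkene sits next to the cation; twofold Stille prenylation and fluoride desilylation finish the route.
Stereochemistry: the single stereocenter C2 (S) is set in the key step by the chiral counter-anion of the Brønsted acid catalyst and is kept by a neutral coupling and a buffered deprotection.

Key step: step 6

Remark: which antipode of the chiral acid leads to the 2S product cannot be foretold; whichever one delivers it is used.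

Step 1
Reactants: 1 5-bromovanillin (3-bromo-4-hydroxy-5-methoxybenzaldehyde)
Product: 2 2,3-dibromo-4-hydroxy-5-methoxybenzaldehyde
Conditions: Br2 (1.3 equiv), Fe powder (cat.), AcOH, rt to 40 °C
Reagents that add atoms: bromine, BrBr
Why: Electrophilic aromatic bromination, in which the free ring position para to the methoxy group and ortho to the formyl group is the more activated of the two that remain, so the second bromine should enter next to the first.

Step 2
Reactants: 2 2,3-dibromo-4-hydroxy-5-methoxybenzaldehyde
Product: 3 2,3-dibromo-4,5-dihydroxybenzaldehyde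
Conditions: BBr3 (2.5 equiv), CH2Cl2, −78 °C to rt; H2O
Reagents that add atoms: none
Why: Lewis acid ether cleavage (BBr3 demethylation), in which bromide attacks the O-methyl group of the boron complex while the aryl bromides and the aldehyde should stay untouched.

Step 3
Reactants: 3 2,3-dibromo-4,5-dihydroxybenzaldehyde
Product: 4 2,3-dibromo-4,5-bis(triisopropylsilyloxy)benzaldehyde
Conditions: TIPSOTf (2.4 equiv), 2,6-lutidine (3 equiv), CH2Cl2, 0 °C to rt
Reagents that add atoms: triisopropylsilyl trifluoromethanesulfonate (TIPSOTf), CC(C)[Si](OS(=O)(=O)C(F)(F)F)(C(C)C)C(C)C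
Why: O-silylation of both phenols by the reactive silyl triflate and a hindered pyridine base; triisopropylsilyl ethers are chosen because they should withstand phenoxide, Brønsted acid and hot Stille conditions and leave with fluoride.

Step 4
Reactants: 5 phloroglucinol (benzene-1,3,5-triol)
Product: 6 3,5-bis(triisopropylsilyloxy)phenol
Conditions: TIPSCl (2.0 equiv), imidazole (4 equiv), DMF, 0 °C to rt; chromatography
Reagents that add atoms: triisopropylsilyl chloride (TIPSCl), CC(C)[Si](Cl)(C(C)C)C(C)C
Why: Statistical silylation of a threefold-symmetric triol, in which two equivalents of silyl chloride should make the bis-silyl ether the main component, separable from mono- and tris-silylated material that can be recycled.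

Step 5
Reactants: 4 2,3-dibromo-4,5-bis(triisopropylsilyloxy)benzaldehyde; 6 3,5-bis(triisopropylsilyloxy)phenol (2.2 equiv)
Product: 8 [2,3-dibromo-4,5-bis(triisopropylsilyloxy)phenyl]bis[3,5-bis(triisopropylsilyloxy)phenoxy]methane, via benzal chloride 7 (not isolated)
Conditions: (COCl)2 (1.5 equiv), Ph3PO (10 mol %), CH2Cl2, rt; evaporate; then 6, NaH (2.3 equiv), THF/DMF, 0 °C to rt
Reagents that add atoms: none
Why: Deoxydichlorination of the aldehyde by the chlorophosphonium salt formed from catalytic Ph3PO and oxalyl chloride, then twofold Williamson-type substitution by the sodium phenoxide, in which the para-silyloxy group makes 7 ionisable, the α-chloro ether formed first is more reactive than 7, and the phenoxide should react at oxygen in the polar aprotic medium.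

Step 6
Reactants: 8 [2,3-dibromo-4,5-bis(triisopropylsilyloxy)phenyl]bis[3,5-bis(triisopropylsilyloxy)phenoxy]methane; 9 ethoxyacetylene (ethyl ethynyl ether, 3 equiv)
Product: 13 (2S)-2-[2,3-dibromo-4,5-bis(triisopropylsilyloxy)phenyl]-5,7-bis(triisopropylsilyloxy)chroman-4-one, via oxocarbenium ion 10 (not isolated), via ketenium ion 11 (not isolated), via enol ether 12 (not isolated)
Conditions: 9 added slowly, 3,3'-bis(2,4,6-triisopropylphenyl)-1,1'-binaphthyl-2,2'-diyl N-triflylphosphoramide (10 mol %, its enantiomer chosen for the 2S product), toluene, −60 to −30 °C; Et3N; then 1 M aq. HCl, THF, 0 °C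
Reagents that add atoms: water, O
Why: Proposed new method: the chiral acid protonates one of the two equivalent aryloxy groups of 8 and expels phenol 6, so that the only ion that can form is the O-aryl oxocarbenium ion 10, held as a contact ion pair by the chiral phosphoramide anion; the nucleophilic terminal carbon of 9 adds to C2 (new C2–C3 bond) to give ketenium ion 11, whose sp carbon C4 is attacked by the ring A carbon ortho to O1 (new C4–C4a bond), and loss of the proton returns the catalyst and gives enol ether 12, which aqueous acid hydrolyses to ketone 13. The closest known reactions are the Povarov reaction in its chiral Brønsted acid catalysed and its alkyne versions, its oxygen analogue that turns aryl oxocarbenium ions and alkenes into chromans, chiral-anion-controlled additions to oxocarbenium ions, and Friedel–Crafts capture of ketenium ions by arenes. Ring C closes as a six-membered ring by Friedel–Crafts attack, in the plane of the C2–C3=C4 unit, on the C=O(+) bond of the ketenium ion (6-exo-dig at that bond, the C3=C4 bond staying in the ring; overall a stepwise formal [4+2]). The stereocenter C2 arises in the first C–C bond formation and is controlled by the catalyst, whose anion should shield one face of the planar oxocarbenium ion while the ortho bromine fixes the conformation of the aryl group. The step needs chemoselectivity: capture of 10 by the alkyne ahead of Friedel–Crafts alkylation of 6 or 8 rests on the higher nucleophilicity and the excess of the ynol ether, and C-closure of 11 ahead of O-closure (an oxetene that would end as an aryl cinnamate) rests on the ring A carbon being activated by three oxygens and closing a six-membered ring; regioselectivity is not in question because the two ortho carbons of the symmetric aryl ether are equivalent.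

Step 7
Reactants: 13 (2S)-2-[2,3-dibromo-4,5-bis(triisopropylsilyloxy)phenyl]-5,7-bis(triisopropylsilyloxy)chroman-4-one; 14 tributyl(3-methylbut-2-en-1-yl)stannane (3 equiv)
Product: 15 (2S)-2-[2,3-bis(3-methylbut-2-en-1-yl)-4,5-bis(triisopropylsilyloxy)phenyl]-5,7-bis(triisopropylsilyloxy)chroman-4-one
Conditions: Pd(PPh3)4 (10 mol %), amine-free DMF, 90 °C, degassed
Reagents that add atoms: none
Why: Twofold Stille coupling, in which zerovalent palladium inserts into each aryl C–Br bond, the allylic stannane transmetalates and reductive elimination at the less substituted allyl terminus should give the linear prenyl groups, all under neutral conditions that do not expose the C2 stereocenter next to the enolisable ketone to base.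

Step 8
Reactants: 15 (2S)-2-[2,3-bis(3-methylbut-2-en-1-yl)-4,5-bis(triisopropylsilyloxy)phenyl]-5,7-bis(triisopropylsilyloxy)chroman-4-one
Product: 16 (2S)-2-[4,5-dihydroxy-2,3-bis(3-methylbut-2-en-1-yl)phenyl]-5,7-dihydroxy-2,3-dihydro-4H-chromen-4-one (the target)
Conditions: HF·pyridine (excess), pyridine, THF, 0 °C to rt, argon
Reagents that add atoms: none
Why: Fluoride cleavage of the four aryl silyl ethers (driven by the strong Si–F bond) in a pyridine-buffered medium that should neither open the flavanone by retro-oxa-Michael reaction, which would racemise C2, nor cyclise a prenyl group onto the neighbouring phenol.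

Compound list
1 | 5-bromovanillin (3-bromo-4-hydroxy-5-methoxybenzaldehyde) | O=Cc1cc(Br)c(O)c(OC)c1 | starting material
2 | 2,3-dibromo-4-hydroxy-5-methoxybenzaldehyde | O=Cc1cc(OC)c(O)c(Br)c1Br | intermediate
3 | 2,3-dibromo-4,5-dihydroxybenzaldehyde | O=Cc1cc(O)c(O)c(Br)c1Br | intermediate
4 | 2,3-dibromo-4,5-bis(triisopropylsilyloxy)benzaldehyde | O=Cc1cc(O[Si](C(C)C)(C(C)C)C(C)C)c(O[Si](C(C)C)(C(C)C)C(C)C)c(Br)c1Br | intermediate
5 | phloroglucinol (benzene-1,3,5-triol) | Oc1cc(O)cc(O)c1 | starting material
6 | 3,5-bis(triisopropylsilyloxy)phenol | Oc1cc(O[Si](C(C)C)(C(C)C)C(C)C)cc(O[Si](C(C)C)(C(C)C)C(C)C)c1 | intermediate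
7 | 2,3-dibromo-1-(dichloromethyl)-4,5-bis(triisopropylsilyloxy)benzene (benzal chloride, not isolated) | ClC(Cl)c1cc(O[Si](C(C)C)(C(C)C)C(C)C)c(O[Si](C(C)C)(C(C)C)C(C)C)c(Br)c1Br | intermediate
8 | [2,3-dibromo-4,5-bis(triisopropylsilyloxy)phenyl]bis[3,5-bis(triisopropylsilyloxy)phenoxy]methane (diaryl acetal of 4) | Brc1c(C(Oc2cc(O[Si](C(C)C)(C(C)C)C(C)C)cc(O[Si](C(C)C)(C(C)C)C(C)C)c2)Oc2cc(O[Si](C(C)C)(C(C)C)C(C)C)cc(O[Si](C(C)C)(C(C)C)C(C)C)c2)cc(O[Si](C(C)C)(C(C)C)C(C)C)c(O[Si](C(C)C)(C(C)C)C(C)C)c1Br | intermediate
9 | ethoxyacetylene (ethyl ethynyl ether) | C#COCC | starting material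
10 | O-aryl oxocarbenium ion from 8 (cation of the ion pair formed by the catalyst anion, not isolated) | Brc1c(C=[O+]c2cc(O[Si](C(C)C)(C(C)C)C(C)C)cc(O[Si](C(C)C)(C(C)C)C(C)C)c2)cc(O[Si](C(C)C)(C(C)C)C(C)C)c(O[Si](C(C)C)(C(C)C)C(C)C)c1Br | intermediate
11 | (S)-ethoxyketenium ion formed by addition of 9 to 10 (not isolated) | Brc1c([C@@H](Oc2cc(O[Si](C(C)C)(C(C)C)C(C)C)cc(O[Si](C(C)C)(C(C)C)C(C)C)c2)C=C=[O+]CC)cc(O[Si](C(C)C)(C(C)C)C(C)C)c(O[Si](C(C)C)(C(C)C)C(C)C)c1Br | intermediate
12 | (2S)-2-[2,3-dibromo-4,5-bis(triisopropylsilyloxy)phenyl]-4-ethoxy-5,7-bis(triisopropylsilyloxy)-2H-chromene (enol ether, not isolated) | Brc1c([C@@H]2C=C(OCC)c3c(O[Si](C(C)C)(C(C)C)C(C)C)cc(O[Si](C(C)C)(C(C)C)C(C)C)cc3O2)cc(O[Si](C(C)C)(C(C)C)C(C)C)c(O[Si](C(C)C)(C(C)C)C(C)C)c1Br | intermediate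
13 | (2S)-2-[2,3-dibromo-4,5-bis(triisopropylsilyloxy)phenyl]-5,7-bis(triisopropylsilyloxy)chroman-4-one | Brc1c([C@@H]2CC(=O)c3c(O[Si](C(C)C)(C(C)C)C(C)C)cc(O[Si](C(C)C)(C(C)C)C(C)C)cc3O2)cc(O[Si](C(C)C)(C(C)C)C(C)C)c(O[Si](C(C)C)(C(C)C)C(C)C)c1Br | intermediate
14 | tributyl(3-methylbut-2-en-1-yl)stannane | CCCC[Sn](CCCC)(CCCC)CC=C(C)C | starting material
15 | (2S)-2-[2,3-bis(3-methylbut-2-en-1-yl)-4,5-bis(triisopropylsilyloxy)phenyl]-5,7-bis(triisopropylsilyloxy)chroman-4-one | CC(C)=CCc1c([C@@H]2CC(=O)c3c(O[Si](C(C)C)(C(C)C)C(C)C)cc(O[Si](C(C)C)(C(C)C)C(C)C)cc3O2)cc(O[Si](C(C)C)(C(C)C)C(C)C)c(O[Si](C(C)C)(C(C)C)C(C)C)c1CC=C(C)C | intermediate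
16 | (2S)-2-[4,5-dihydroxy-2,3-bis(3-methylbut-2-en-1-yl)phenyl]-5,7-dihydroxy-2,3-dihydro-4H-chromen-4-one | CC(C)=CCc1c([C@@H]2CC(=O)c3c(O)cc(O)cc3O2)cc(O)c(O)c1CC=C(C)C | target

Total step count: 8. Longest linear sequence: 7 steps (steps 1, 2, 3, 5, 6, 7, 8, from 5-bromovanillin).

Steps most likely to fail

1. Step 6 (bears the label). Three processes may go wrong:
- the facial selectivity may be poor, because the bulky ion pair is only loosely organised;
- the acid may consume the ynol ether before the acetal ionises;
- the oxocarbenium ion may alkylate the electron-rich aryl ethers intermolecularly.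

The fallback uses known chemistry, sets out from aldehyde 4 and comes back at 13. Commercial 2,4,6-trihydroxyacetophenone is bis-silylated (TIPSCl, imidazole, DMF) to 1-[2-hydroxy-4,6-bis(triisopropylsilyloxy)phenyl]ethanone F1. Its dianion (LiN(i-Pr)2, 2.2 equiv, THF, −78 °C) adds to 4 in an aldol reaction to give the racemic β-hydroxy ketone 3-[2,3-dibromo-4,5-bis(triisopropylsilyloxy)phenyl]-3-hydroxy-1-[2-hydroxy-4,6-bis(triisopropylsilyloxy)phenyl]propan-1-one F2. An intramolecular Mitsunobu etherification (PPh3, DIAD, THF, 0 °C) closes ring C to the racemic flavanone F3. Kinetic resolution by asymmetric transfer hydrogenation (RuCl[(S,S)-TsDPEN](p-cymene) or its (R,R) antipode, HCO2H/Et3N), run with the antipode that reduces the (2R) ketone faster, should turn that enantiomer into the cis-flavan-4-ol F4 and leave (2S)-13, which goes on to step 7.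

2. Step 7. Three processes may go wrong:
- the second oxidative addition, at a C–Br bond flanked on both sides, may stall after the first coupling;
- the allyl group may be transferred at its substituted end (reverse prenyl);
- palladium hydride may move the prenyl double bond.

The fallback sets out from 13 and comes back at 15, and makes no new compound. The prenyl unit is brought in as an electrophile in a nickel-catalysed reductive cross-electrophile coupling of the two aryl bromides with prenyl acetate (NiCl2(dme), 4,4'-di-tert-butyl-2,2'-bipyridine, Zn powder, DMA, 40 °C). This needs no allyl–metal reagent, and the π-allylnickel intermediate should couple at its less hindered terminus.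

3. Step 5. Three processes may go wrong:
- the ionisable benzal chloride may hydrolyse;
- the ambident phenoxide may be alkylated at carbon;
- the substitution may stop after the first aryloxy group, because of crowding next to the ortho bromine.

The fallback sets out from 4 and comes back at 8. The aldehyde is converted (HC(OMe)3, PPTS, MeOH) into 2,3-dibromo-1-(dimethoxymethyl)-4,5-bis(triisopropylsilyloxy)benzene F5. Acid-catalysed acetal exchange of F5 with 6 (2.5 equiv, PPTS, toluene, 5 Å molecular sieves, reduced pressure, with methanol removed as it forms) should then give diaryl acetal 8 without a halide intermediate.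

Further compounds
F1 | step 6 | 1-[2-hydroxy-4,6-bis(triisopropylsilyloxy)phenyl]ethanone | CC(=O)c1c(O)cc(O[Si](C(C)C)(C(C)C)C(C)C)cc1O[Si](C(C)C)(C(C)C)C(C)C
F2 | step 6 | racemic 3-[2,3-dibromo-4,5-bis(triisopropylsilyloxy)phenyl]-3-hydroxy-1-[2-hydroxy-4,6-bis(triisopropylsilyloxy)phenyl]propan-1-one | Brc1c(C(O)CC(=O)c2c(O)cc(O[Si](C(C)C)(C(C)C)C(C)C)cc2O[Si](C(C)C)(C(C)C)C(C)C)cc(O[Si](C(C)C)(C(C)C)C(C)C)c(O[Si](C(C)C)(C(C)C)C(C)C)c1Br
F3 | step 6 | racemic 2-[2,3-dibromo-4,5-bis(triisopropylsilyloxy)phenyl]-5,7-bis(triisopropylsilyloxy)chroman-4-one | Brc1c(C2CC(=O)c3c(O[Si](C(C)C)(C(C)C)C(C)C)cc(O[Si](C(C)C)(C(C)C)C(C)C)cc3O2)cc(O[Si](C(C)C)(C(C)C)C(C)C)c(O[Si](C(C)C)(C(C)C)C(C)C)c1Br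
F4 | step 6 | (2R,4R)-2-[2,3-dibromo-4,5-bis(triisopropylsilyloxy)phenyl]-5,7-bis(triisopropylsilyloxy)chroman-4-ol (cis) | Brc1c([C@H]2C[C@@H](O)c3c(O[Si](C(C)C)(C(C)C)C(C)C)cc(O[Si](C(C)C)(C(C)C)C(C)C)cc3O2)cc(O[Si](C(C)C)(C(C)C)C(C)C)c(O[Si](C(C)C)(C(C)C)C(C)C)c1Br
F0 | step 7 | none | none
F5 | step 5 | 2,3-dibromo-1-(dimethoxymethyl)-4,5-bis(triisopropylsilyloxy)benzene | COC(OC)c1cc(O[Si](C(C)C)(C(C)C)C(C)C)c(O[Si](C(C)C)(C(C)C)C(C)C)c(Br)c1Br
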